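The constants send the partner to decay, to the forward step and to the side step, and we fold the first two into one number.

    partner → decomposed reagent (k1 = 0.062 s⁻¹)
    starting material + 2 partner → side product (k2 = 6400 M⁻² s⁻¹)
    starting material + partner ⇌ target (K3 = 16000 M⁻¹, k3 = 16 M⁻¹ s⁻¹)

| flask | starting material | partner | time | remark |
|---|---|---|---|---|
| blue | 1.0 mM | 2.00 mM | 80 s | everything together at the start |
| amber | 1.0 mM | 2.00 mM (fed, over 1.0 min) | 80 s | all else is in the flask from the start; the feed brings no volume worth counting |
| ochre | 1.0 mM (fed, over 1.0 min) | 2.00 mM | 80 s | all else is in the flask from the start; the feed brings no volume worth counting |

- which flask leads in amount of target, in percent of the starting material charged ("all alike" within 1.5 percentage points) (blue / amber / ochre / all alike)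
- how much target is there at the end, in percent of the starting material charged: blue
- how much target is there at the end, in percent of the starting material charged: amber
- how much target is there at the end, in percent of the starting material charged: ochre

- a doubled species enters its step squared and goes two at a time
- run time (blue): 80 s

- We reckon with the fraction of starting material left, not the fraction made.
- Partner decays with a lifetime of 16.1 s. Decay is faster than the forward step takes partner with starting material at full charge, so as a first reckoning we let decay set how long partner lasts.
- Starting material then falls pseudo-first-order, at the forward constant times partner. The exposure number is forward constant times partner charge times partner lifetime, 0.516. The fraction left by the forward step is e to the minus this number.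
- Blue and amber have the same charge, so we give both this exposure. The fraction left is 0.597, which gives about 40.3% of the charge as target.
- Ochre's starting material comes in over 1.0 min, longer than the partner's lifetime. Its average exposure shrinks to 0.139, which gives about 13.0%.
- One number is not enough, since it cannot part blue from amber. The side step over the forward step goes as partner, 0.800 at full charge. Amber's feed holds partner near 0.269 of its charge, which makes the ratio 0.215.
- So we commit to amber first and ochre last. We expect our percentages to run high: they leave out the side step and the way back.
- The forecast says amber, with blue 27.1%, amber 30.5% and ochre 8.8%. Its ground: “keeping partner low favours target”.
- The simulation gives amber: blue 27.2%, amber 30.4%, ochre 9.16%.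
- Amber is not at rest at 80.0 s. Its remaining partner, 4.93% of the charge, carries an exposure of 0.0254, which we reckon at about 1.7 percentage points of further target. Yet at ten times the time amber's target stands at 17.3%, with starting material up from 65.3% to 78.3%.
- Ochre keeps 0.381% of its partner, an exposure of 0.00197, and at ten times the time its target goes from 9.16% to 5.19%.

The constants were drawn at random within sensible limits; the rest is arithmetic.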